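**Strategy.** Ring atoms are called C1 (quaternary), C2 (CH), C3 (alkylidene carbon), C4, C5 (CH2) and C6 (carbinol). Everything rests on closing the cyclohexane across its bare C4–C5 ethano bridge, which sits between two carbons that can each be a carbonyl derivative: C3 as the stereodefined (E)-enol triflate of a β-keto ester and C6 as a methyl ketone. Vinylmagnesium bromide then acts, in one flask, as an ethane-1,2-diyl dianion: Felkin–Anh addition to the ketone forms C5–C6 and sets C6, and hydroboration with intramolecular B-alkyl Suzuki coupling forms C3–C4 with retention, which fixes the (Z)-enal geometry. The acyclic precursor carries the C1–C2 diad from one enantioselective Ireland–Claisen rearrangement.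

Key step: step 14

Assumption: the (R)-phosphoric acid of step 1 and the (R,R)-diazaborolidine of step 10 are taken to be the enantiomers that deliver the drawn configurations (otherwise their antipodes are used), and acid 13 is taken as a catalogue compound.

**Step 1**
Reactants: 1 3-methylbut-2-enal
Product: 2 (R)-6-methylhept-5-en-1-yn-4-ol
Conditions: (R)-TRIP (3,3′-bis(2,4,6-triisopropylphenyl)-BINOL hydrogen phosphate, 5 mol%), 4 Å MS, toluene, −20 °C
Reagents that add atoms: allenylboronic acid pinacol ester, C=C=CB1OC(C)(C)C(C)(C)O1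
Why: Chiral phosphoric acid-catalysed propargylation of the aldehyde by the allenylboronate through a closed six-membered transition state (SE2′ transfer) should give the homopropargylic alcohol, the catalyst setting the (R)-carbinol centre.

**Step 2**
Reactants: 2 (R)-6-methylhept-5-en-1-yn-4-ol
Product: 3 (R)-TBS ether of 2
Conditions: TBSCl, imidazole, DMF, rt
Reagents that add atoms: tert-butyldimethylsilyl chloride, CC(C)(C)[Si](C)(C)Cl
Why: Standard silyl ether protection masks the carbinol for the organometallic steps.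

**Step 3**
Reactants: 3 (R)-TBS ether of 2
Product: 5 (R,E)-tert-butyl[(1-iodo-2,6-dimethylhepta-1,5-dien-4-yl)oxy]dimethylsilane, via alkenyldimethylalane 4 (not isolated)
Conditions: Me3Al, Cp2ZrCl2 (25 mol%), CH2Cl2, −20 °C to rt; then I2, THF, −30 °C
Reagents that add atoms: trimethylaluminium, C[Al](C)C; iodine, II
Why: Zirconium-catalysed carboalumination (Negishi carboalumination) adds methyl and aluminium syn across the terminal alkyne with methyl on the internal carbon, and iodinolysis with retention should give the (E)-iodide.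

**Step 4**
Reactants: 6 geranyl acetate
Product: 7 (2E,6E)-8-hydroxy-3,7-dimethylocta-2,6-dien-1-yl acetate
Conditions: SeO2 (cat.), t-BuOOH, salicylic acid (cat.), CH2Cl2, rt
Reagents that add atoms: tert-butyl hydroperoxide, CC(C)(C)OO
Why: SeO2 allylic oxidation (ene reaction then 2,3-sigmatropic shift) is selective for the (E)-methyl group of the terminal trisubstituted alkene.

**Step 5**
Reactants: 7 (2E,6E)-8-hydroxy-3,7-dimethylocta-2,6-dien-1-yl acetate
Product: 8 (2E,6E)-3,7-dimethyl-8-oxoocta-2,6-dien-1-yl acetate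
Conditions: MnO2, CH2Cl2, rt
Reagents that add atoms: none
Why: MnO2 oxidation of the primary allylic alcohol should give the enal without touching the acetate or the alkenes.

**Step 6**
Reactants: 8 (2E,6E)-3,7-dimethyl-8-oxoocta-2,6-dien-1-yl acetate
Product: 9 (2E,6E)-3,7-dimethylnona-2,6,8-trien-1-yl acetate
Conditions: Ph3PCH3Br, KN(SiMe3)2, THF, −78 to 0 °C
Reagents that add atoms: methyltriphenylphosphonium bromide, C[P+](c1ccccc1)(c1ccccc1)c1ccccc1.[Br-]
Why: Wittig methylenation of the enal gives the terminal diene and leaves the (E)-trisubstituted alkene untouched.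

**Step 7**
Reactants: 9 (2E,6E)-3,7-dimethylnona-2,6,8-trien-1-yl acetate
Product: 10 (2E,6E)-3,7-dimethylnona-2,6,8-trien-1-ol
Conditions: K2CO3 (cat.), MeOH, rt
Reagents that add atoms: none
Why: Base-catalysed transesterification (methanolysis) frees the allylic alcohol.

**Step 8**
Reactants: 10 (2E,6E)-3,7-dimethylnona-2,6,8-trien-1-ol; 5 (R,E)-vinyl iodide
Product: 12 (2E,6E,10E,13R)-13-[(tert-butyldimethylsilyl)oxy]-3,7,11,15-tetramethylhexadeca-2,6,10,14-tetraen-1-ol, via alkylborane 11 (not isolated)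
Conditions: 9-BBN (2.2 equiv), THF, 0 °C to rt; then 5, Pd(dppf)Cl2 (5 mol%), AsPh3, Cs2CO3, DMF/H2O, rt
Reagents that add atoms: none
Why: 9-BBN hydroborates only the monosubstituted alkene, with boron on the terminal carbon, and the B-alkyl Suzuki–Miyaura coupling proceeds with retention of the (E)-iodide geometry.

**Step 9**
Reactants: 12 (13R)-silyloxy tetraenol; 13 5-[(tert-butyldimethylsilyl)oxy]pentanoic acid
Product: 14 allylic ester of 12 with 13
Conditions: EDC·HCl, DMAP (cat.), CH2Cl2, rt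
Reagents that add atoms: none
Why: Carbodiimide esterification (Steglich esterification) joins the allylic alcohol and the acid under neutral conditions.

**Step 10**
Reactants: 14 allylic ester
Product: 16 (2R,3S,6E,10E,13R)-3-ethenyl-3,7,11,15-tetramethyl-2-[3-(TBS-oxy)propyl]-13-(TBS-oxy)hexadeca-6,10,14-trienoic acid, via boron enolate 15 (not isolated)
Conditions: (R,R)-2-bromo-4,5-diphenyl-1,3-bis(p-tolylsulfonyl)-1,3,2-diazaborolidine, i-Pr2NEt, CH2Cl2, −78 to 4 °C; aqueous work-up
Reagents that add atoms: none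
Why: Enantioselective boron ester-enolate Claisen rearrangement (Ireland–Claisen type): the Z(O)-boron enolate and the (2E)-allyl unit react through a chair in which the silyloxypropyl group and the side chain are equatorial, which sets the C1–C2 relative configuration, and the C2-symmetric diazaborolidine selects the enolate face and so both absolute configurations.

**Step 11**
Reactants: 16 Claisen acid
Product: 17 γ-keto acid (C6 methyl ketone)
Conditions: PdCl2 (10 mol%), Cu(OAc)2, O2 (1 atm), DMA/H2O 7:1, rt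
Reagents that add atoms: water, O
Why: Tsuji–Wacker oxidation (Markovnikov hydroxypalladation) converts the only monosubstituted alkene into the methyl ketone, and any enol lactone from competing carboxypalladation hydrolyses to the same keto acid.

**Step 12**
Reactants: 17 γ-keto acid
Product: 19 β-keto ester (epimers at the α-carbon), via acyl imidazolide 18 (not isolated)
Conditions: CDI, THF, rt; then KO2CCH(CH3)CO2Et, MgCl2, Et3N, THF, 50 °C
Reagents that add atoms: ethyl potassium methylmalonate, CCOC(=O)C(C)C(=O)[O-].[K+]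
Why: Decarboxylative Claisen condensation of the acyl imidazolide with the magnesium enolate of the malonate half-ester gives the β-keto ester, and these soft conditions do not enolise the methyl ketone.

**Step 13**
Reactants: 19 β-keto ester
Product: 20 (E)-enol triflate (OTf trans to CO2Et)
Conditions: Tf2O, aq. Me4NOH, toluene, 0 °C
Reagents that add atoms: trifluoromethanesulfonic anhydride, FC(F)(F)S(=O)(=O)OS(=O)(=O)C(F)(F)F
Why: O-Triflation of the non-chelated tetramethylammonium enolate of the β-keto ester (dipole-minimised geometry) should give the (E)-enol triflate, while the far less acidic methyl ketone stays untouched.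

**Step 14**
Reactants: 20 (E)-enol triflate
Product: 23 cyclised ethyl (Z)-ester with C6 carbinol, via vinyl carbinol 21 (not isolated), via alkylborane 22 (not isolated)
Conditions: CH2=CHMgBr, LaCl3·2LiCl, THF, −78 °C, then AcOH; 9-BBN, THF, 0 °C to rt; Pd(dppf)Cl2 (10 mol%), AsPh3, Cs2CO3, DMF/H2O, rt, high dilution
Reagents that add atoms: vinylmagnesium bromide, C=C[Mg]Br
Why: Lanthanum-activated 1,2-addition of the Grignard reagent to the methyl ketone forms C5–C6, anti-Markovnikov hydroboration puts boron on C4, and oxidative addition of zerovalent palladium into the alkenyl C3–OTf bond, transmetalation and reductive elimination form C3–C4. The closest known reaction type is the hydroboration/intramolecular B-alkyl Suzuki–Miyaura annulation of an ω-alkenyl alkenyl triflate, here fed by a Grignard addition in the same flask. The six-membered ring closes in the coupling event, by C(sp3)–C(sp2) reductive elimination from a seven-membered palladacycle. C6 is set in the acyclic addition by the C1 quaternary centre (Felkin–Anh: the branched C2 substituent anti to the nucleophile, which passes the C1 methyl rather than the C1 side chain), and the exocyclic alkene keeps the triflate geometry because oxidative addition and reductive elimination proceed with retention. The step needs ketone-over-ester and ketone-over-triflate chemoselectivity, secured by LaCl3·2LiCl at −78 °C and a cold acetic acid quench that stops the alkoxide from displacing the triflate, and vinyl-over-trisubstituted-alkene selectivity, secured by 9-BBN.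

**Step 15**
Reactants: 23 cyclised ethyl ester
Product: 24 primary allylic alcohol
Conditions: i-Bu2AlH (4 equiv), CH2Cl2, −78 to 0 °C
Reagents that add atoms: none
Why: i-Bu2AlH reduction of the conjugated ester should give the allylic alcohol without conjugate reduction of the hindered tetrasubstituted alkene.

**Step 16**
Reactants: 24 primary allylic alcohol
Product: 25 bis-silyl (Z)-enal
Conditions: MnO2, CH2Cl2, rt
Reagents that add atoms: none
Why: MnO2 oxidises only the primary allylic alcohol (allylic alcohol oxidation), the tertiary alcohol and the silyl ethers being inert.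

**Step 17**
Reactants: 25 bis-silyl (Z)-enal
Product: 26 target
Conditions: Bu4NF, AcOH (1:1), THF, rt
Reagents that add atoms: none
Why: Buffered fluoride desilylation removes both silyl ethers, and the acetic acid buffer protects the enal from base-induced isomerisation.

**Compound list**
1 | 3-methylbut-2-enal | CC(C)=CC=O | starting material
2 | (R)-6-methylhept-5-en-1-yn-4-ol | CC(C)=C[C@H](O)CC#C | intermediate
3 | (R)-tert-butyldimethyl[(6-methylhept-5-en-1-yn-4-yl)oxy]silane | CC(C)=C[C@H](O[Si](C)(C)C(C)(C)C)CC#C | intermediate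
4 | (E)-alkenyldimethylalane from 3 | CC(C)=C[C@H](O[Si](C)(C)C(C)(C)C)C/C(C)=C/[Al](C)C | intermediate
5 | (R,E)-tert-butyl[(1-iodo-2,6-dimethylhepta-1,5-dien-4-yl)oxy]dimethylsilane | CC(C)=C[C@H](O[Si](C)(C)C(C)(C)C)C/C(C)=C/I | intermediate
6 | geranyl acetate | CC(C)=CCC/C(C)=C/COC(C)=O | starting material
7 | (2E,6E)-8-hydroxy-3,7-dimethylocta-2,6-dien-1-yl acetate | OC/C(C)=C/CC/C(C)=C/COC(C)=O | intermediate
8 | (2E,6E)-3,7-dimethyl-8-oxoocta-2,6-dien-1-yl acetate | O=C/C(C)=C/CC/C(C)=C/COC(C)=O | intermediate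
9 | (2E,6E)-3,7-dimethylnona-2,6,8-trien-1-yl acetate | C=C/C(C)=C/CC/C(C)=C/COC(C)=O | intermediate
10 | (2E,6E)-3,7-dimethylnona-2,6,8-trien-1-ol | C=C/C(C)=C/CC/C(C)=C/CO | intermediate
11 | B-[(3E,7E)-9-hydroxy-3,7-dimethylnona-3,7-dien-1-yl]-9-BBN | B1(CC/C(C)=C/CC/C(C)=C/CO)C2CCCC1CCC2 | intermediate
12 | (2E,6E,10E,13R)-13-[(tert-butyldimethylsilyl)oxy]-3,7,11,15-tetramethylhexadeca-2,6,10,14-tetraen-1-ol | CC(C)=C[C@H](O[Si](C)(C)C(C)(C)C)C/C(C)=C/CC/C(C)=C/CC/C(C)=C/CO | intermediate
13 | 5-[(tert-butyldimethylsilyl)oxy]pentanoic acid | CC(C)(C)[Si](C)(C)OCCCCC(=O)O | starting material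
14 | ester of 12 with 13 | CC(C)=C[C@H](O[Si](C)(C)C(C)(C)C)C/C(C)=C/CC/C(C)=C/CC/C(C)=C/COC(=O)CCCCO[Si](C)(C)C(C)(C)C | intermediate
15 | Z(O)-boron enolate of 14 with the (R,R)-diazaborolidine | CC(C)=C[C@H](O[Si](C)(C)C(C)(C)C)C/C(C)=C/CC/C(C)=C/CC/C(C)=C/CO/C(OB1N(S(=O)(=O)c2ccc(C)cc2)[C@H](c2ccccc2)[C@H](N1S(=O)(=O)c1ccc(C)cc1)c1ccccc1)=C/CCCO[Si](C)(C)C(C)(C)C | intermediate
16 | (2R,3S,6E,10E,13R)-Claisen acid (C1 methyl/vinyl quaternary centre, C2 silyloxypropyl) | CC(C)=C[C@H](O[Si](C)(C)C(C)(C)C)C/C(C)=C/CC/C(C)=C/CC[C@](C=C)(C)[C@@H](CCCO[Si](C)(C)C(C)(C)C)C(=O)O | intermediate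
17 | γ-keto acid (acetyl on C1, C1 and C2 as in 16) | CC(C)=C[C@H](O[Si](C)(C)C(C)(C)C)C/C(C)=C/CC/C(C)=C/CC[C@](C(C)=O)(C)[C@@H](CCCO[Si](C)(C)C(C)(C)C)C(=O)O | intermediate
18 | acyl imidazolide of 17 | CC(C)=C[C@H](O[Si](C)(C)C(C)(C)C)C/C(C)=C/CC/C(C)=C/CC[C@](C(C)=O)(C)[C@@H](CCCO[Si](C)(C)C(C)(C)C)C(=O)n1ccnc1 | intermediate
19 | ethyl 2-methyl-3-oxo ester from 17 (epimers at the α-carbon) | CC(C)=C[C@H](O[Si](C)(C)C(C)(C)C)C/C(C)=C/CC/C(C)=C/CC[C@](C(C)=O)(C)[C@@H](CCCO[Si](C)(C)C(C)(C)C)C(=O)C(C)C(=O)OCC | intermediate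
20 | (E)-enol triflate of 19 (OTf cis to the α-methyl) | CC(C)=C[C@H](O[Si](C)(C)C(C)(C)C)C/C(C)=C/CC/C(C)=C/CC[C@](C(C)=O)(C)[C@@H](CCCO[Si](C)(C)C(C)(C)C)/C(OS(=O)(=O)C(F)(F)F)=C(/C)C(=O)OCC | intermediate
21 | tertiary vinyl carbinol from 20 (C6 R) | CC(C)=C[C@H](O[Si](C)(C)C(C)(C)C)C/C(C)=C/CC/C(C)=C/CC[C@]([C@](C)(O)C=C)(C)[C@@H](CCCO[Si](C)(C)C(C)(C)C)/C(OS(=O)(=O)C(F)(F)F)=C(/C)C(=O)OCC | intermediate
22 | B-alkyl-9-BBN from 21 (boron on C4) | CC(C)=C[C@H](O[Si](C)(C)C(C)(C)C)C/C(C)=C/CC/C(C)=C/CC[C@]([C@](C)(O)CCB1C2CCCC1CCC2)(C)[C@@H](CCCO[Si](C)(C)C(C)(C)C)/C(OS(=O)(=O)C(F)(F)F)=C(/C)C(=O)OCC | intermediate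
23 | cyclohexane ethyl (Z)-ester, ring centres as in the target, both alcohols silylated | CC(C)=C[C@H](O[Si](C)(C)C(C)(C)C)C/C(C)=C/CC/C(C)=C/CC[C@]1(C)[C@@H](CCCO[Si](C)(C)C(C)(C)C)/C(=C(/C)C(=O)OCC)CC[C@@]1(C)O | intermediate
24 | primary allylic alcohol from 23 | CC(C)=C[C@H](O[Si](C)(C)C(C)(C)C)C/C(C)=C/CC/C(C)=C/CC[C@]1(C)[C@@H](CCCO[Si](C)(C)C(C)(C)C)/C(=C(/C)CO)CC[C@@]1(C)O | intermediate
25 | bis-TBS ether of the target | CC(C)=C[C@H](O[Si](C)(C)C(C)(C)C)C/C(C)=C/CC/C(C)=C/CC[C@]1(C)[C@@H](CCCO[Si](C)(C)C(C)(C)C)/C(=C(/C)C=O)CC[C@@]1(C)O | intermediate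
26 | target (ring C1 R, C2 S, C6 R; side-chain carbinol R; (Z)-enal) | CC(C)=C[C@H](O)C/C(C)=C/CC/C(C)=C/CC[C@]1(C)[C@@H](CCCO)/C(=C(/C)C=O)CC[C@@]1(C)O | target

**Step count.** Total: 17 steps. Longest linear sequence: 14 steps (6 to 26, steps 4–17).

**Steps most likely to fail**

Step 14. The acyclic facial selectivity at C6 may be low, because the ketone addition must distinguish a methyl from a CH2 chain on C1, and the tertiary alkoxide may displace the triflate by intramolecular addition–elimination before the coupling. Fallback: setting out from 20, B-alkyl Suzuki–Miyaura coupling with the 9-BBN adduct of 4-methoxybenzyl vinyl ether (Pd(dppf)Cl2, AsPh3, Cs2CO3) would give the 2-(4-methoxybenzyloxy)ethyl enoate F1. DDQ would give the primary alcohol F2, and I2/PPh3/imidazole the primary iodide F3. SmI2 with catalytic NiI2 in THF would then close the ring by an intramolecular Barbier reaction through a chair-like organosamarium transition state, so that C6 is set in a cyclic array, and the route is rejoined at 23.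

Step 10. Enolate-geometry control may be incomplete, or enantioselection low, when the quaternary centre is formed. Fallback: setting out from 14, the classical Ireland–Claisen rearrangement (LiN(i-Pr)2, Me3SiCl, THF/HMPA, Z(O) ketene acetal) would give 16 together with its C1,C2-antipodal diastereomer F4. Esterification with (R)-pantolactone (DCC, DMAP) would give the pantolactone ester F5 (from 16) and the pantolactone ester F6 (from F4), separable by chromatography. LiOH/H2O2 cleavage of F5 returns 16.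

Step 13. E/Z control may erode in O-sulfonylation of the tetrasubstituted enolate. Fallback: setting out from 19, tosylation with TsCl, N-methylimidazole and Et3N, in which an N-sulfonylammonium species traps the non-chelated enolate, would give the (E)-enol tosylate F7. Vinylmagnesium bromide/LaCl3·2LiCl addition (vinyl carbinol F8), 9-BBN hydroboration (alkylborane F9) and ring closure with Pd(OAc)2/SPhos/K3PO4 would rejoin the route at 23.

**Further compounds**
F1 | step 14 | 2-(4-methoxybenzyloxy)ethyl enoate from 20 | CC(C)=C[C@H](O[Si](C)(C)C(C)(C)C)C/C(C)=C/CC/C(C)=C/CC[C@](C(C)=O)(C)[C@@H](CCCO[Si](C)(C)C(C)(C)C)/C(CCOCc1ccc(OC)cc1)=C(/C)C(=O)OCC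
F2 | step 14 | primary alcohol from F1 | CC(C)=C[C@H](O[Si](C)(C)C(C)(C)C)C/C(C)=C/CC/C(C)=C/CC[C@](C(C)=O)(C)[C@@H](CCCO[Si](C)(C)C(C)(C)C)/C(CCO)=C(/C)C(=O)OCC
F3 | step 14 | primary iodide from F2 | CC(C)=C[C@H](O[Si](C)(C)C(C)(C)C)C/C(C)=C/CC/C(C)=C/CC[C@](C(C)=O)(C)[C@@H](CCCO[Si](C)(C)C(C)(C)C)/C(CCI)=C(/C)C(=O)OCC
F4 | step 10 | C1,C2-antipodal diastereomer of 16 | CC(C)=C[C@H](O[Si](C)(C)C(C)(C)C)C/C(C)=C/CC/C(C)=C/CC[C@@](C=C)(C)[C@H](CCCO[Si](C)(C)C(C)(C)C)C(=O)O
F5 | step 10 | (R)-pantolactone ester of 16 | CC(C)=C[C@H](O[Si](C)(C)C(C)(C)C)C/C(C)=C/CC/C(C)=C/CC[C@](C=C)(C)[C@@H](CCCO[Si](C)(C)C(C)(C)C)C(=O)O[C@H]1C(=O)OCC1(C)C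
F6 | step 10 | (R)-pantolactone ester of F4 | CC(C)=C[C@H](O[Si](C)(C)C(C)(C)C)C/C(C)=C/CC/C(C)=C/CC[C@@](C=C)(C)[C@H](CCCO[Si](C)(C)C(C)(C)C)C(=O)O[C@H]1C(=O)OCC1(C)C
F7 | step 13 | (E)-enol tosylate of 19 | CC(C)=C[C@H](O[Si](C)(C)C(C)(C)C)C/C(C)=C/CC/C(C)=C/CC[C@](C(C)=O)(C)[C@@H](CCCO[Si](C)(C)C(C)(C)C)/C(OS(=O)(=O)c1ccc(C)cc1)=C(/C)C(=O)OCC
F8 | step 13 | tertiary vinyl carbinol from F7 | CC(C)=C[C@H](O[Si](C)(C)C(C)(C)C)C/C(C)=C/CC/C(C)=C/CC[C@]([C@](C)(O)C=C)(C)[C@@H](CCCO[Si](C)(C)C(C)(C)C)/C(OS(=O)(=O)c1ccc(C)cc1)=C(/C)C(=O)OCC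
F9 | step 13 | B-alkyl-9-BBN from F8 | CC(C)=C[C@H](O[Si](C)(C)C(C)(C)C)C/C(C)=C/CC/C(C)=C/CC[C@]([C@](C)(O)CCB1C2CCCC1CCC2)(C)[C@@H](CCCO[Si](C)(C)C(C)(C)C)/C(OS(=O)(=O)c1ccc(C)cc1)=C(/C)C(=O)OCC
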